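(The constants used here are invented; the rest is arithmetic.)

Two flasks, one question.

the same everywhere: substrate 0.012 M; coupling partner 0.0180 M; free catalyst 24 µM; second catalyst 6.0 µM; time 2.5 min
- red: temperature 30 °C
- grey: temperature 60 °C

    coupling partner + second catalyst + intermediate → second catalyst + target (k1 = 6.2 × 10⁶ M⁻² s⁻¹, Ea1 = 9.00 kJ mol⁻¹)
    target ⇌ isomer of the product (K2 = 0.64, k2 = 0.0071 s⁻¹, Ea2 = 104 kJ mol⁻¹, ΔH2 = −55.0 kJ mol⁻¹)
    substrate + free catalyst ⇌ free catalyst + intermediate (K3 = 0.28, k3 = 3900 M⁻¹ s⁻¹, Ea3 = 14.0 kJ mol⁻¹, ΔH3 = 9.00 kJ mol⁻¹)
    coupling partner → decomposition product (k4 = 1.1 × 10⁻⁵ s⁻¹, Ea4 = 104 kJ mol⁻¹)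
    (constants at 60 °C)

- constants are those at 60 °C; use the activation energies and enthalpies for any other temperature

* the best flask by share of target in all that became target or isomer of the product; "all alike" if 1.5 percentage points covers them all (red / grey / all alike)
* share of target in all that became target or isomer of the product, red
* share of target in all that became target or isomer of the product, grey

Two chemists disagree over these flasks. The first holds to thermodynamic control: in grey the pair of target and isomer of the product relaxes with a half-life of 0.635 min, shorter than the 2.5 min allowed, so in her view the pair stands at equilibrium when read. That makes the fraction of target 61.0% in grey, while in red, with the enthalpy −55.0 kJ mol⁻¹, the constant rises to 4.57 and the fraction falls to 18.0%, so she picks grey.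

The second chemist, on whose side I stand, holds to kinetic control and counts instead. The relaxation constant, the forward plus the backward constant of step 2 at the flask's own temperature, is 0.0182 s⁻¹ in grey. In red the forward constant drops to 1.73 × 10⁻⁴ s⁻¹, which gives a relaxation constant of 2.11 × 10⁻⁴ s⁻¹. Multiplied by the time target has lived, this constant gives a count, and the excess of target's fraction over equilibrium shrinks as the exponential of minus that count. The red half-life is 54.8 min, longer than the time allowed.

My first round pretends target is born at the start. The counts are 2.73 in grey and 0.0316 in red, which give 63.5% and 97.4%.

Then I put that answer back in. If grey's substrate is consumed, the partner falls by 0.667 of its charge, so midway 0.667 of it remains. In my reckoning the intermediate is then drained at 0.446 s⁻¹ against a return of 0.334 s⁻¹, and the substrate feeds target at 0.0535 s⁻¹, faster than the relaxation. Late birth multiplies the remaining excess by 1.52, so my grey figure becomes 64.8%. Red I leave at its first round, which late birth raises a little, and it stays above grey.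

The forecast takes the same side: red is best, with 98% for red (range 97.5% to 98.4%) and 65.2% for grey (range 64% to 66.5%). It starts from “The substrate/intermediate pool is in fast pre-equilibrium” and takes a mean formation time near 28 s in grey, where mine is 18.7 s, and my grey figure lies 0.40 percentage points below its number.

The simulation gives 98.0% for red and 65.2% for grey, so red is best. Read earlier, grey leaves the forecast's range, its answer having moved 5 points at 1.73 min, while at 25.0 min, a count of 27.3, grey stands at 61.0%, the first chemist's figure, which is where her view holds for grey. For red at 25.0 min the count is 0.316, which gives 77.8%, and red stands there at 78.3%.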